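A direct plan would start from a bought bicyclic core, 6-bromoisatin A1, and would N-methylate it, remove the C3 carbonyl by hydrazone formation and Wolff–Kishner reduction to reach 6-bromo-1-methylindolin-2-one A2, brominate the ring to 5,6-dibromo-1-methylindolin-2-one A3, deoxybrominate the lactam to 2,5,6-tribromo-1-methyl-1H-indole A4, and finish with a Mannich reaction at C3 and N-oxidation.
Its weakest points would be:
- The hydrazone/Wolff–Kishner pair on the way from A1 to A2: two steps that form no bond of the target and only delete an oxygen that came with the starting material, inside a four-step linear run-up to a simple oxindole.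
- The ring bromination of A2 to A3: the choice between C5 and C7, and against the acidic C3 methylene, rests on small differences, and a wrong isomer could not be corrected later.
- The lactam deoxybromination of A3 to A4: hot, HBr-releasing conditions that would make a 3-unsubstituted 2-bromoindole, an acid-labile class, which must then undergo a Mannich reaction although three bromines deactivate it.

**Retrosynthetic overview**
- Target ⇒ (N-oxidation) gramine 15 ⇒ (ipso-bromodesilylation at C2) 2-silylgramine 11 ⇒ (Larock heteroannulation, forming C3–C3a and N1–C2) 4,5-dibromo-2-iodo-N-methylaniline 6 + silylpropargylamine 10.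
- Structural hook: the C2(Br)–C3(CH2NMe2) edge of the pyrrole ring is an alkyne in disguise. C3 with its whole aminomethyl arm and C2 with silicon as a stand-in for bromine are the two carbons of Me3Si–C≡C–CH2NMe2.
- Ring order: the benzene ring is bought with both bromines in place (3,4-dibromoaniline), and the pyrrole ring is closed last onto it, in one operation, from two fragments.
- Avoided by design: no carbonyl is carried only to be deleted; the benzo ring is never brominated (the one aromatic substitution, iodination, has a single unhindered site); there is no lactam deoxybromination, no 3-unsubstituted 2-bromoindole and no Mannich reaction on a bromine-deactivated indole.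

Key step: step 4

Remark: the target has no stereocentre; paraformaldehyde is entered in the compound list as its monomer, formaldehyde.

Step 1
Reactants: 1 3,4-dibromoaniline; 2 iodine monochloride
Product: 3 4,5-dibromo-2-iodoaniline
Conditions: ICl (1.0 eq), AcOH, rt; aq Na2S2O3 quench
Reagents that add atoms: iodine monochloride, ClI
Why: Electrophilic aromatic iodination is directed by the amino group to its ortho positions (para is blocked by bromine), and of the two only the one not flanked by a bromine is open to the large iodine, which places the iodide on the carbon that becomes C3a.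

Step 2
Reactants: 3 4,5-dibromo-2-iodoaniline; 4 paraformaldehyde
Product: 6 4,5-dibromo-2-iodo-N-methylaniline, via N-(methoxymethyl)aniline adduct 5 (not isolated)
Conditions: (CH2O)n (2 eq), NaOMe (5 eq), MeOH, reflux; then NaBH4 (2 eq), reflux
Reagents that add atoms: paraformaldehyde (formaldehyde), C=O
Why: Reductive N-methylation through the hemiaminal ether should stop at the secondary amine because the hydride is added only after the mono-adduct has formed, and NaBH4 leaves the three aryl halides untouched.

Step 3
Reactants: 7 N,N-dimethylprop-2-yn-1-amine; 8 chlorotrimethylsilane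
Product: 10 N,N-dimethyl-3-(trimethylsilyl)prop-2-yn-1-amine, via lithium acetylide 9 (not isolated)
Conditions: n-BuLi (1.05 eq), THF, −78 °C; Me3SiCl (1.1 eq), −78 °C to rt; distillation
Reagents that add atoms: chlorotrimethylsilane, C[Si](C)(C)Cl
Why: Deprotonation of the terminal alkyne by n-BuLi and C-silylation of the acetylide is a standard alkyne silylation to which the tertiary amine is inert.

Step 4
Reactants: 6 4,5-dibromo-2-iodo-N-methylaniline; 10 N,N-dimethyl-3-(trimethylsilyl)prop-2-yn-1-amine
Product: 11 1-[5,6-dibromo-1-methyl-2-(trimethylsilyl)-1H-indol-3-yl]-N,N-dimethylmethanamine (2-silylgramine)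
Conditions: Pd(OAc)2 (5 mol%), LiCl (1 eq), Na2CO3 (3 eq), 10 (2.5 eq), DMF, 90–100 °C, N2
Reagents that add atoms: N,N-dimethyl-3-(trimethylsilyl)prop-2-yn-1-amine, C[Si](C)(C)C#CCN(C)C
Why: Larock heteroannulation: zerovalent palladium formed from Pd(OAc)2 inserts into the C–I bond of 6, the arylpalladium adds syn across the alkyne of 10 with the aryl group going to the carbon that carries CH2NMe2 and palladium to the carbon that carries silicon, the N–H nitrogen displaces halide to give a six-membered azapalladacycle, and C–N reductive elimination returns zerovalent palladium. The closest known reaction type is the annulation of N-methyl-2-iodoanilines with 1-silylalkynes, including silylalkynes that carry a tertiary amine, which gives 2-silylindoles. The pyrrole ring is closed in a formal [3+2] sense, C3–C3a by carbopalladation and N1–C2 by reductive elimination, and no stereocentre is formed. Two selectivities are needed: the regiochemistry of insertion, secured by the bulk of SiMe3, which takes the place next to the long C–Pd bond and so ends at C2, and insertion into C–I in preference to C–Br, secured by the weaker C–I bond under ligand-free conditions at or below 100 °C. In one operation the step should deliver the whole bicyclic core, the complete C3 side chain and a C2 substituent that marks the place of the last bromine.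

Step 5
Reactants: 11 1-[5,6-dibromo-1-methyl-2-(trimethylsilyl)-1H-indol-3-yl]-N,N-dimethylmethanamine; 12 N-bromosuccinimide
Product: 15 2,5,6-tribromo-1-methylgramine [1-(2,5,6-tribromo-1-methyl-1H-indol-3-yl)-N,N-dimethylmethanamine], via silylgramine trifluoroacetate 13 (not isolated), via tribromogramine trifluoroacetate 14 (not isolated)
Conditions: CF3CO2H (2 eq), CH2Cl2, −20 °C; NBS (1.05 eq), −20 to 0 °C, dark; aq NaHCO3/Na2S2O3 work-up
Reagents that add atoms: N-bromosuccinimide, O=C1CCC(=O)N1Br
Why: Electrophilic ipso-bromodesilylation of a 2-silylindole: with the amine protonated (no lone pair for retro-Mannich loss of the arm, no N-bromination) the bromonium source attacks the pyrrole ring and the silyl group leaves from C2, while any molecule that is protodesilylated first should be brominated at the same carbon by the C3-attack/1,2-shift path of 3-substituted indoles, so both paths converge on 15.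

Step 6
Reactants: 15 2,5,6-tribromo-1-methylgramine; 16 3-chloroperoxybenzoic acid (mCPBA)
Product: 17 2,5,6-tribromo-1-methylgramine N-oxide [1-(2,5,6-tribromo-1-methyl-1H-indol-3-yl)-N,N-dimethylmethanamine N-oxide] (target)
Conditions: mCPBA (1.05 eq), CH2Cl2, 0 °C; filtration through basic alumina (CH2Cl2/MeOH)
Reagents that add atoms: mCPBA, OOC(=O)c1cccc(Cl)c1
Why: Peracid N-oxidation of the trialkylamine should be far faster than attack on the C2=C3 bond of an indole deactivated by three bromines, basic alumina holds back the 3-chlorobenzoic acid, and no stereocentre is created.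

## Compound list

1 | 3,4-dibromoaniline | Nc1ccc(Br)c(Br)c1 | starting material
2 | iodine monochloride | ClI | starting material
3 | 4,5-dibromo-2-iodoaniline | Nc1cc(Br)c(Br)cc1I | intermediate
4 | paraformaldehyde (as formaldehyde) | C=O | starting material
5 | 4,5-dibromo-2-iodo-N-(methoxymethyl)aniline | COCNc1cc(Br)c(Br)cc1I | intermediate (not isolated)
6 | 4,5-dibromo-2-iodo-N-methylaniline | CNc1cc(Br)c(Br)cc1I | intermediate
7 | N,N-dimethylprop-2-yn-1-amine | C#CCN(C)C | starting material
8 | chlorotrimethylsilane | C[Si](C)(C)Cl | starting material
9 | lithium 3-(dimethylamino)prop-1-yn-1-ide | [Li]C#CCN(C)C | intermediate (not isolated)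
10 | N,N-dimethyl-3-(trimethylsilyl)prop-2-yn-1-amine | C[Si](C)(C)C#CCN(C)C | intermediate
11 | 1-[5,6-dibromo-1-methyl-2-(trimethylsilyl)-1H-indol-3-yl]-N,N-dimethylmethanamine | Cn1c([Si](C)(C)C)c(CN(C)C)c2cc(Br)c(Br)cc21 | intermediate
12 | N-bromosuccinimide | O=C1CCC(=O)N1Br | starting material
13 | 1-[5,6-dibromo-1-methyl-2-(trimethylsilyl)-1H-indol-3-yl]-N,N-dimethylmethanaminium trifluoroacetate | Cn1c([Si](C)(C)C)c(C[NH+](C)C)c2cc(Br)c(Br)cc21.[O-]C(=O)C(F)(F)F | intermediate (not isolated)
14 | 1-(2,5,6-tribromo-1-methyl-1H-indol-3-yl)-N,N-dimethylmethanaminium trifluoroacetate | Cn1c(Br)c(C[NH+](C)C)c2cc(Br)c(Br)cc21.[O-]C(=O)C(F)(F)F | intermediate (not isolated)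
15 | 2,5,6-tribromo-1-methylgramine [1-(2,5,6-tribromo-1-methyl-1H-indol-3-yl)-N,N-dimethylmethanamine] | Cn1c(Br)c(CN(C)C)c2cc(Br)c(Br)cc21 | intermediate
16 | 3-chloroperoxybenzoic acid (mCPBA) | OOC(=O)c1cccc(Cl)c1 | starting material
17 | 2,5,6-tribromo-1-methylgramine N-oxide | Cn1c(Br)c(C[N+](C)(C)[O-])c2cc(Br)c(Br)cc21 | target

Total step count: 6. Longest linear sequence: 5 (steps 1, 2, 4, 5, 6); step 3 is a one-step side branch.

**Steps most likely to fail**

Step 4 (heteroannulation). Zerovalent palladium may insert into the C–Br bonds of substrate or product, the alkyne may lose its silyl group before insertion, or coordination of the amine may invert the regiochemistry of insertion. The fallback would close the pyrrole ring stepwise. It sets out from 6, which would be coupled at the C–I bond with ethynyltrimethylsilane (PdCl2(PPh3)2, CuI, Et3N, rt, Sonogashira coupling) to 4,5-dibromo-N-methyl-2-[(trimethylsilyl)ethynyl]aniline F1. KOt-Bu in NMP at rt should desilylate F1 and cyclise the anilide (5-endo-dig hydroamination) to 5,6-dibromo-1-methyl-1H-indole F2. A classical Mannich reaction (aq Me2NH, CH2O, AcOH) should give 5,6-dibromo-1-methylgramine F3. NBS on the trifluoroacetate salt of F3 should brominate C2 (3-bromoindolenine, 1,2-shift), and the sequence comes back to the route at 15.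

Step 5 (ipso-bromination). If protonation is incomplete, attack of the bromonium source at C3 may be followed by retro-Mannich loss of the aminomethyl arm, or the amine may be oxidised. The fallback would make the C2–Br bond without any cationic intermediate at C3. It sets out from 11, which would be protodesilylated with CF3CO2H in CH2Cl2 to 5,6-dibromo-1-methylgramine F3 (the compound also met in the fallback for step 4). C–H borylation at C2 with bis(pinacolato)diboron under [Ir(OMe)(cod)]2/4,4′-di-tert-butyl-2,2′-bipyridine catalysis (tolerant of aryl bromides) should give 1-[5,6-dibromo-1-methyl-2-(4,4,5,5-tetramethyl-1,3,2-dioxaborolan-2-yl)-1H-indol-3-yl]-N,N-dimethylmethanamine F4. Bromodeboronation with CuBr2 in MeOH/H2O comes back to the route at 15.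

Step 2 (mono-N-methylation). Formation of the hemiaminal ether may stall at the hindered, electron-poor nitrogen, or methylation may run on to the tertiary amine. The fallback would bring the methyl carbon in as an acyl group. It sets out from 3, which would be formylated with acetic formic anhydride (HCO2H/Ac2O) to N-(4,5-dibromo-2-iodophenyl)formamide F5. Reduction of the formamide with BH3·SMe2 in THF comes back to the route at 6.

## Further compounds

F1 | step 4 | 4,5-dibromo-N-methyl-2-[(trimethylsilyl)ethynyl]aniline | CNc1cc(Br)c(Br)cc1C#C[Si](C)(C)C
F2 | step 4 | 5,6-dibromo-1-methyl-1H-indole | Cn1ccc2cc(Br)c(Br)cc21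
F3 | step 4 | 5,6-dibromo-1-methylgramine [1-(5,6-dibromo-1-methyl-1H-indol-3-yl)-N,N-dimethylmethanamine] | Cn1cc(CN(C)C)c2cc(Br)c(Br)cc21
F4 | step 5 | 1-[5,6-dibromo-1-methyl-2-(4,4,5,5-tetramethyl-1,3,2-dioxaborolan-2-yl)-1H-indol-3-yl]-N,N-dimethylmethanamine | Cn1c(B2OC(C)(C)C(C)(C)O2)c(CN(C)C)c2cc(Br)c(Br)cc21
F5 | step 2 | N-(4,5-dibromo-2-iodophenyl)formamide | O=CNc1cc(Br)c(Br)cc1I
A1 | direct plan | 6-bromoisatin (6-bromoindoline-2,3-dione) | O=C1Nc2cc(Br)ccc2C1=O
A2 | direct plan | 6-bromo-1-methylindolin-2-one | CN1C(=O)Cc2ccc(Br)cc21
A3 | direct plan | 5,6-dibromo-1-methylindolin-2-one | CN1C(=O)Cc2cc(Br)c(Br)cc21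
A4 | direct plan | 2,5,6-tribromo-1-methyl-1H-indole | Cn1c(Br)cc2cc(Br)c(Br)cc21
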